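**Strategy.** Everything rests on closing the 14-membered carbocycle last at C13–C14 (cembrane numbering), the bond between the CH2 on the lactone β-carbon C1 and the allylic carbinol carbon. The key step exploits that C2–C13 is an intact E,E,E-farnesyl chain whose oxidised terminal E-methyl carbon (C13) is a 2-methyl-2-enal. A primary C14 alkylchromium, generated under neutral cobalt/chromium conditions from the acyclic iodo-enal 15, adds 1,2 to that enal in the presence of the finished cis-fused α-methylene-γ-butyrolactone ring. That ring is installed earlier by catalytic asymmetric 2-alkoxycarbonylallylboration of a farnesal. Oxidation and CBS reduction then set C13 before acetylation.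

Key step: step 12

Remarks (assumptions). Locants follow cembrane numbering: C1 = lactone β-CH, C2 = lactone O–CH, C3=C4, C7=C8 and C11=C12 = the three E-alkenes, C13 = acetoxy carbon, C14 = ring CH2, C15/C16/C17 = α-carbon, carbonyl and exocyclic methylene. The facial sense of (R)-TRIP in step 8 is taken by analogy with its allyl- and crotylboronate additions; the antipodal catalyst is used if the sense proves opposite.

**Step 1**
Reactants: 1 methyl acrylate; 2 (tert-butyldimethylsilyloxy)acetaldehyde
Product: 3 methyl 4-[(tert-butyldimethylsilyl)oxy]-3-hydroxy-2-methylidenebutanoate (racemic)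
Conditions: DABCO (1,4-diazabicyclo[2.2.2]octane, 0.5 equiv), neat in excess 1, rt
Reagents that add atoms: none
Why: Morita–Baylis–Hillman reaction of an activated α-silyloxy aldehyde; the new stereocentre is irrelevant because it becomes sp2 in step 3.

**Step 2**
Reactants: 3 Baylis–Hillman alcohol
Product: 4 methyl 3-acetoxy-4-[(tert-butyldimethylsilyl)oxy]-2-methylidenebutanoate (racemic)
Conditions: AcCl, pyridine, CH2Cl2, 0 °C
Reagents that add atoms: acetyl chloride CC(=O)Cl
Why: Simple O-acylation of the secondary allylic alcohol at low temperature, which should avoid allylic transposition of the acetate.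

**Step 3**
Reactants: 4 Baylis–Hillman acetate
Product: 5 methyl (2E)-4-[(tert-butyldimethylsilyl)oxy]-2-[(4,4,5,5-tetramethyl-1,3,2-dioxaborolan-2-yl)methyl]but-2-enoate
Conditions: B2pin2, CuCl (10 mol %), LiCl, KOAc, DMF, rt
Reagents that add atoms: bis(pinacolato)diboron CC1(C)OB(OC1(C)C)B1OC(C)(C)C(C)(C)O1
Why: Copper–boryl SN2' substitution of the allylic acetate (Hosomi–Miyaura-type borylation) should give the trisubstituted alkene with CH2OSi trans to the ester, i.e. cis to CH2B, the geometry that avoids A(1,3) strain with the ester.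

**Step 4**
Reactants: 6 (2E,6E)-farnesyl acetate
Product: 7 (2E,6E,10E)-12-hydroxy-3,7,11-trimethyldodeca-2,6,10-trien-1-yl acetate
Conditions: SeO2 (cat.), t-BuOOH, salicylic acid (cat.), CH2Cl2, rt
Reagents that add atoms: tert-butyl hydroperoxide CC(C)(C)OO (terminal oxidant; oxygen delivered through catalytic SeO2, O=[Se]=O)
Why: SeO2 allylic oxidation (ene reaction then [2,3]-shift) should select the E-methyl of the terminal, most electron-rich trisubstituted alkene, the 2,3-alkene being deactivated by the allylic acetate.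

**Step 5**
Reactants: 7 hydroxy acetate
Product: 8 (2E,6E,10E)-12-[(tert-butyldimethylsilyl)oxy]-3,7,11-trimethyldodeca-2,6,10-trien-1-yl acetate
Conditions: TBSCl, imidazole, DMF, rt
Reagents that add atoms: tert-butyldimethylsilyl chloride CC(C)(C)[Si](C)(C)Cl
Why: Standard silylation of a primary allylic alcohol.

**Step 6**
Reactants: 8 silyl ether acetate
Product: 9 (2E,6E,10E)-12-[(tert-butyldimethylsilyl)oxy]-3,7,11-trimethyldodeca-2,6,10-trien-1-ol
Conditions: K2CO3 (cat.), MeOH, rt
Reagents that add atoms: none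
Why: Methanolysis removes the acetate while the silyl ether is stable to mild base.

**Step 7**
Reactants: 9 allylic alcohol
Product: 10 (2E,6E,10E)-12-[(tert-butyldimethylsilyl)oxy]-3,7,11-trimethyldodeca-2,6,10-trienal
Conditions: MnO2, CH2Cl2, rt
Reagents that add atoms: none
Why: MnO2 oxidises the allylic alcohol to the enal under neutral conditions, which should preserve the 2E geometry.

**Step 8**
Reactants: 10 silyloxy farnesal; 5 allylboronate
Product: 12 (4R,5S)-4-{[(tert-butyldimethylsilyl)oxy]methyl}-5-[(1E,5E,9E)-11-[(tert-butyldimethylsilyl)oxy]-2,6,10-trimethylundeca-1,5,9-trien-1-yl]-3-methylideneoxolan-2-one, via syn-hydroxy ester 11 (not isolated)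
Conditions: (R)-TRIP [(R)-3,3'-bis(2,4,6-triisopropylphenyl)-1,1'-binaphthyl-2,2'-diyl hydrogen phosphate, C50H57O4P, 10 mol %], 4 Å MS, toluene, 0 °C to rt; then PPTS (cat.), toluene, 40 °C
Reagents that add atoms: none
Why: Chiral-phosphoric-acid-catalysed allylboration through a closed six-membered chair transition state: the E-boronate holds CH2OSi cis to CH2B, so that group is axial and the syn adduct results (C1 relative to C2), the catalyst selects the aldehyde face (C2 = S), and lactonisation of the syn-hydroxy ester gives the cis-lactone.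

**Step 9**
Reactants: 12 bis-silyl lactone
Product: 13 (4R,5S)-4-(hydroxymethyl)-5-[(1E,5E,9E)-11-hydroxy-2,6,10-trimethylundeca-1,5,9-trien-1-yl]-3-methylideneoxolan-2-one
Conditions: HF·pyridine, pyridine, THF, 0 °C to rt
Reagents that add atoms: none
Why: Buffered fluoride desilylation is compatible with the base-sensitive α-methylene lactone and removes both primary silyl ethers.

**Step 10**
Reactants: 13 diol
Product: 14 (4R,5S)-4-(hydroxymethyl)-3-methylidene-5-[(1E,5E,9E)-2,6,10-trimethyl-11-oxoundeca-1,5,9-trien-1-yl]oxolan-2-one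
Conditions: MnO2, CH2Cl2, rt
Reagents that add atoms: none
Why: MnO2 oxidises only the allylic primary alcohol (C13) and leaves the saturated C14 alcohol untouched.

**Step 11**
Reactants: 14 hydroxy enal
Product: 15 (4S,5S)-4-(iodomethyl)-3-methylidene-5-[(1E,5E,9E)-2,6,10-trimethyl-11-oxoundeca-1,5,9-trien-1-yl]oxolan-2-one
Conditions: PPh3, I2, imidazole, CH2Cl2, 0 °C
Reagents that add atoms: iodine II
Why: Appel-type (Garegg–Samuelsson) iodination of the primary alcohol under near-neutral conditions tolerated by the enal and the methylene lactone; the descriptor at C1 changes only through ligand priority.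

**Step 12**
Reactants: 15 iodo enal
Product: 17 (1S,2S,3E,7E,11E)-13-hydroxycembra-3,7,11,15(17)-tetraen-16,2-olide (both C13 epimers), via alkylchromium dichloride 16 (not isolated)
Conditions: CrCl2 (8 equiv), cobalt phthalocyanine C32H16CoN8 (0.2 equiv), DMF, 25 °C, 15 added by syringe pump over 12 h (final 3 mM); aqueous work-up
Reagents that add atoms: none
Why: Monovalent cobalt phthalocyanine (formed by CrCl2 reduction) displaces the primary iodide, the alkylcobalt homolyses and the C14 radical is captured by a second CrCl2 to give the alkyl trivalent-chromium species 16, which adds 1,2 to the chromium-bound C13 enal carbonyl; the closest known reaction type is the Takai–Utimoto cobalt-catalysed alkylchromium addition to aldehydes, run here as a Nozaki–Hiyama–Kishi-type macrocyclisation. The 14-membered carbocycle closes in a 14-exo-trig mode (C14 onto the C13 carbonyl carbon, oxygen exocyclic). The new stereocentre C13 is governed only by the conformation of the macrocyclic transition state (C12 methyl and cis-lactone bias), which is not relied upon, because both epimers converge in steps 13 and 14. The step needs chemoselectivity for the aldehyde over the lactone carbonyl, the C15=C17 acceptor and 1,4-addition, which the low basicity and aldehyde selectivity of alkylchromium reagents should secure, and ring closure over oligomerisation, which slow addition and the three conformation-restricting E-trisubstituted alkenes should secure. Capture of the C14 radical by CrCl2 should outrun 3-exo attack on the neighbouring C15=C17 bond.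

**Step 13**
Reactants: 17 macrocyclic allylic alcohols
Product: 18 (1S,2S,3E,7E,11E)-13-oxocembra-3,7,11,15(17)-tetraen-16,2-olide
Conditions: Dess–Martin periodinane, NaHCO3, CH2Cl2, 0 °C to rt
Reagents that add atoms: none
Why: Dess–Martin oxidation converts both C13 epimers into one enone without touching the alkenes or the lactone.

**Step 14**
Reactants: 18 macrocyclic enone
Product: 19 (1S,2S,3E,7E,11E,13R)-13-hydroxycembra-3,7,11,15(17)-tetraen-16,2-olide
Conditions: (S)-2-methyl-CBS-oxazaborolidine (C18H20BNO, 1 equiv), catecholborane, toluene, −78 °C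
Reagents that add atoms: none
Why: Corey–Bakshi–Shibata reduction with the α-methylalkenyl group as the large substituent and C14H2 as the small one, so the (S)-catalyst should deliver hydride to give 13R, and catecholborane at low temperature should spare the methylene lactone.

**Step 15**
Reactants: 19 (13R)-alcohol
Product: 20 (1S,2S,3E,7E,11E,13R)-13-acetoxycembra-3,7,11,15(17)-tetraen-16,2-olide (target)
Conditions: Ac2O, pyridine, DMAP (cat.), CH2Cl2, 0 °C to rt
Reagents that add atoms: acetic anhydride CC(=O)OC(C)=O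
Why: Acetylation of the secondary allylic alcohol with retention at C13.

**Compound list**
1 | methyl acrylate | C=CC(=O)OC | starting material
2 | (tert-butyldimethylsilyloxy)acetaldehyde | O=CCO[Si](C)(C)C(C)(C)C | starting material
3 | methyl 4-[(tert-butyldimethylsilyl)oxy]-3-hydroxy-2-methylidenebutanoate (racemic) | C=C(C(=O)OC)C(O)CO[Si](C)(C)C(C)(C)C | intermediate
4 | methyl 3-acetoxy-4-[(tert-butyldimethylsilyl)oxy]-2-methylidenebutanoate (racemic) | C=C(C(=O)OC)C(OC(C)=O)CO[Si](C)(C)C(C)(C)C | intermediate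
5 | methyl (2E)-4-[(tert-butyldimethylsilyl)oxy]-2-[(4,4,5,5-tetramethyl-1,3,2-dioxaborolan-2-yl)methyl]but-2-enoate | COC(=O)/C(CB1OC(C)(C)C(C)(C)O1)=C/CO[Si](C)(C)C(C)(C)C | intermediate
6 | (2E,6E)-farnesyl acetate | CC(=O)OC/C=C(\C)CC/C=C(\C)CCC=C(C)C | starting material
7 | (2E,6E,10E)-12-hydroxy-3,7,11-trimethyldodeca-2,6,10-trien-1-yl acetate | CC(=O)OC/C=C(\C)CC/C=C(\C)CC/C=C(\C)CO | intermediate
8 | (2E,6E,10E)-12-[(tert-butyldimethylsilyl)oxy]-3,7,11-trimethyldodeca-2,6,10-trien-1-yl acetate | CC(=O)OC/C=C(\C)CC/C=C(\C)CC/C=C(\C)CO[Si](C)(C)C(C)(C)C | intermediate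
9 | (2E,6E,10E)-12-[(tert-butyldimethylsilyl)oxy]-3,7,11-trimethyldodeca-2,6,10-trien-1-ol | OC/C=C(\C)CC/C=C(\C)CC/C=C(\C)CO[Si](C)(C)C(C)(C)C | intermediate
10 | (2E,6E,10E)-12-[(tert-butyldimethylsilyl)oxy]-3,7,11-trimethyldodeca-2,6,10-trienal | O=C/C=C(\C)CC/C=C(\C)CC/C=C(\C)CO[Si](C)(C)C(C)(C)C | intermediate
11 | methyl (3R,4S,5E,9E,13E)-15-[(tert-butyldimethylsilyl)oxy]-3-{[(tert-butyldimethylsilyl)oxy]methyl}-4-hydroxy-6,10,14-trimethyl-2-methylidenepentadeca-5,9,13-trienoate (syn-hydroxy ester) | COC(=O)C(=C)[C@H](CO[Si](C)(C)C(C)(C)C)[C@@H](O)/C=C(\C)CC/C=C(\C)CC/C=C(\C)CO[Si](C)(C)C(C)(C)C | intermediate (not isolated)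
12 | (4R,5S)-4-{[(tert-butyldimethylsilyl)oxy]methyl}-5-[(1E,5E,9E)-11-[(tert-butyldimethylsilyl)oxy]-2,6,10-trimethylundeca-1,5,9-trien-1-yl]-3-methylideneoxolan-2-one | C=C1C(=O)O[C@@H](/C=C(\C)CC/C=C(\C)CC/C=C(\C)CO[Si](C)(C)C(C)(C)C)[C@H]1CO[Si](C)(C)C(C)(C)C | intermediate
13 | (4R,5S)-4-(hydroxymethyl)-5-[(1E,5E,9E)-11-hydroxy-2,6,10-trimethylundeca-1,5,9-trien-1-yl]-3-methylideneoxolan-2-one | C=C1C(=O)O[C@@H](/C=C(\C)CC/C=C(\C)CC/C=C(\C)CO)[C@H]1CO | intermediate
14 | (4R,5S)-4-(hydroxymethyl)-3-methylidene-5-[(1E,5E,9E)-2,6,10-trimethyl-11-oxoundeca-1,5,9-trien-1-yl]oxolan-2-one | C=C1C(=O)O[C@@H](/C=C(\C)CC/C=C(\C)CC/C=C(\C)C=O)[C@H]1CO | intermediate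
15 | (4S,5S)-4-(iodomethyl)-3-methylidene-5-[(1E,5E,9E)-2,6,10-trimethyl-11-oxoundeca-1,5,9-trien-1-yl]oxolan-2-one | C=C1C(=O)O[C@@H](/C=C(\C)CC/C=C(\C)CC/C=C(\C)C=O)[C@H]1CI | intermediate
16 | alkylchromium dichloride of 15 (C14–CrCl2 in place of C14–I, same configuration, trivalent chromium) | C=C1C(=O)O[C@@H](/C=C(\C)CC/C=C(\C)CC/C=C(\C)C=O)[C@H]1C[Cr](Cl)Cl | intermediate (not isolated)
17 | (1S,2S,3E,7E,11E)-13-hydroxycembra-3,7,11,15(17)-tetraen-16,2-olide, both C13 epimers | C=C1C(=O)O[C@H]2/C=C(\C)CC/C=C(\C)CC/C=C(\C)C(O)C[C@@H]12 | intermediate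
18 | (1S,2S,3E,7E,11E)-13-oxocembra-3,7,11,15(17)-tetraen-16,2-olide | C=C1C(=O)O[C@H]2/C=C(\C)CC/C=C(\C)CC/C=C(\C)C(=O)C[C@@H]12 | intermediate
19 | (1S,2S,3E,7E,11E,13R)-13-hydroxycembra-3,7,11,15(17)-tetraen-16,2-olide | C=C1C(=O)O[C@H]2/C=C(\C)CC/C=C(\C)CC/C=C(\C)[C@H](O)C[C@@H]12 | intermediate
20 | (1S,2S,3E,7E,11E,13R)-13-acetoxycembra-3,7,11,15(17)-tetraen-16,2-olide | C=C1C(=O)O[C@H]2/C=C(\C)CC/C=C(\C)CC/C=C(\C)[C@H](OC(C)=O)C[C@@H]12 | target

**Step count.** Total: 15 steps. Longest linear sequence: 12 steps (steps 4–15, from farnesyl acetate 6).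

**Three steps most likely to fail**

1. Step 12 (key step). The alkylchromium may be protonated or reduced before it finds the distant enal, or may add intermolecularly, so that ring closure loses to reduction and oligomerisation. Fallback (a cross-electrophile ketone closure of the same bond): setting out from 15, Pinnick oxidation (NaClO2, NaH2PO4, 2-methyl-2-butene, t-BuOH/H2O) should give (2E,6E,10E)-11-[(2S,3S)-3-(iodomethyl)-4-methylidene-5-oxooxolan-2-yl]-2,6,10-trimethylundeca-2,6,10-trienoic acid F1. 2,2'-Dipyridyl disulfide and PPh3 should then convert it into its S-(pyridin-2-yl) thioester F2. Nickel/zirconium-mediated reductive coupling of the alkyl iodide with the thioester [NiBr2(dtbbpy), Cp2ZrCl2, Zn, DMI, rt, slow addition] should close the C13–C14 bond directly at the ketone level. The route is rejoined at enone 18.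

2. Step 8. The electron-poor, ester-substituted boronate may be activated too weakly by the phosphoric acid, so that facial and syn selectivity are eroded, or C2 may ionise during the acid lactonisation. Fallback (racemic syn-selective addition followed by kinetic resolution): setting out from 10 and 5, Sc(OTf)3-catalysed allylboration in toluene at rt should give the syn-hydroxy ester as a racemate, i.e. 11 together with its enantiomer, methyl (3S,4R,5E,9E,13E)-15-[(tert-butyldimethylsilyl)oxy]-3-{[(tert-butyldimethylsilyl)oxy]methyl}-4-hydroxy-6,10,14-trimethyl-2-methylidenepentadeca-5,9,13-trienoate F3. Sharpless kinetic resolution [Ti(OiPr)4, L-(+)-diisopropyl tartrate, t-BuOOH, 4 Å MS, CH2Cl2, −20 °C, run past half conversion] should epoxidise the fast-reacting F3 to the erythro 5,6-epoxy alcohol F4 and leave 11. Lactonisation of recovered 11 (PPTS, toluene) returns to the route at 12.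

3. Step 9 (and the free C14 alcohol carried through steps 10 and 11). The liberated C14 hydroxyl can attack the lactone carbonyl, so acyl migration to the isomeric, less substituted γ-lactone may compete during desilylation, oxidation or iodination. Fallback (no free C14 alcohol at any stage): setting out from 12, Ph3PBr2 in CH2Cl2 should convert both silyl ethers directly into bromides, giving (4S,5S)-4-(bromomethyl)-5-[(1E,5E,9E)-11-bromo-2,6,10-trimethylundeca-1,5,9-trien-1-yl]-3-methylideneoxolan-2-one F5. Ganem oxidation with N-methylmorpholine N-oxide in MeCN should turn only the allylic bromide into the enal, giving (4S,5S)-4-(bromomethyl)-3-methylidene-5-[(1E,5E,9E)-2,6,10-trimethyl-11-oxoundeca-1,5,9-trien-1-yl]oxolan-2-one F6. F6 is cyclised under the step 12 conditions with added NaI (through 16), and the route is rejoined at 17.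

**Further compounds**
F1 | step 12 | (2E,6E,10E)-11-[(2S,3S)-3-(iodomethyl)-4-methylidene-5-oxooxolan-2-yl]-2,6,10-trimethylundeca-2,6,10-trienoic acid | C=C1C(=O)O[C@@H](/C=C(\C)CC/C=C(\C)CC/C=C(\C)C(=O)O)[C@H]1CI
F2 | step 12 | S-(pyridin-2-yl) (2E,6E,10E)-11-[(2S,3S)-3-(iodomethyl)-4-methylidene-5-oxooxolan-2-yl]-2,6,10-trimethylundeca-2,6,10-trienethioate | C=C1C(=O)O[C@@H](/C=C(\C)CC/C=C(\C)CC/C=C(\C)C(=O)Sc2ccccn2)[C@H]1CI
F3 | step 8 | methyl (3S,4R,5E,9E,13E)-15-[(tert-butyldimethylsilyl)oxy]-3-{[(tert-butyldimethylsilyl)oxy]methyl}-4-hydroxy-6,10,14-trimethyl-2-methylidenepentadeca-5,9,13-trienoate (enantiomer of 11) | COC(=O)C(=C)[C@@H](CO[Si](C)(C)C(C)(C)C)[C@H](O)/C=C(\C)CC/C=C(\C)CC/C=C(\C)CO[Si](C)(C)C(C)(C)C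
F4 | step 8 | erythro 5,6-epoxide of F3 (epoxy alcohol from the fast-reacting enantiomer) | COC(=O)C(=C)[C@@H](CO[Si](C)(C)C(C)(C)C)[C@H](O)[C@@H]1O[C@@]1(C)CC/C=C(\C)CC/C=C(\C)CO[Si](C)(C)C(C)(C)C
F5 | step 9 | (4S,5S)-4-(bromomethyl)-5-[(1E,5E,9E)-11-bromo-2,6,10-trimethylundeca-1,5,9-trien-1-yl]-3-methylideneoxolan-2-one | C=C1C(=O)O[C@@H](/C=C(\C)CC/C=C(\C)CC/C=C(\C)CBr)[C@H]1CBr
F6 | step 9 | (4S,5S)-4-(bromomethyl)-3-methylidene-5-[(1E,5E,9E)-2,6,10-trimethyl-11-oxoundeca-1,5,9-trien-1-yl]oxolan-2-one | C=C1C(=O)O[C@@H](/C=C(\C)CC/C=C(\C)CC/C=C(\C)C=O)[C@H]1CBr
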